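Everything rests on disconnecting ring B at C1'–C6' and C2'–C3', so that ring B is not brought in as an arene but grown on the chromone. In one operation a [4+2] cycloaddition between a 2-ethynylchromone and (E)-1-methoxy-3-(trimethylsilyloxy)buta-1,3-diene, followed by loss of methanol and of the silyl group, creates ring B as a 4'-phenol. The step exploits the para relationship in ring B: C1' sits on C2 of ring C, the β-carbon of the C4 carbonyl, which makes the ethynyl terminus electrophilic and steers the diene oxygen to C4'. The precursor is 2-ethynyl-5,6,7,8-tetramethoxychromone, with ring A complete and C3 unsubstituted; C3–OH is added last.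

Key step: step 5

Remark: 1,2,3,4-tetramethoxybenzene carries only four of the five oxygens of ring A, so the fifth (the later O1) is introduced before acylation; C3 and the alkyne terminus of the dienophile are left as C–H, because a donor at C3 would feed electron density to the alkyne terminus and an acceptor there would make C2=C3 the better dienophile; compounds 14 and 18 are racemic, all others are achiral.

Step 1
Reactants: 1 1,2,3,4-tetramethoxybenzene
Product: 4 2,3,4,5-tetramethoxyphenol, via aryllithium 2 (not isolated), via arylboronate 3 (not isolated)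
Conditions: n-BuLi, TMEDA, THF, 0 °C; B(OMe)3, −78 °C → rt; AcOH, 30% aq. H2O2, 0 °C → rt
Reagents that add atoms: hydrogen peroxide, SMILES OO
Why: Directed ortho-metalation of the symmetric arene at its only kind of C–H (ortho to OMe), borylation of the aryllithium and peroxide oxidation of the C–B bond (1,2-aryl shift from boron to oxygen) form a standard one-flask arene hydroxylation that installs the fifth oxygen of ring A, the later O1.

Step 2
Reactants: 4 2,3,4,5-tetramethoxyphenol
Product: 6 1-(2-hydroxy-3,4,5,6-tetramethoxyphenyl)ethan-1-one, via difluoroboron chelate 5 (not isolated)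
Conditions: AcOH, BF3·OEt2, 80 °C; then H2O, 60 °C
Reagents that add atoms: acetic acid, SMILES CC(=O)O
Why: Friedel–Crafts acylation (or O-acylation and Fries rearrangement) by BF3-activated acetic acid can take place only at C6, the single unsubstituted ring carbon, which lies ortho to the hydroxyl, and the ketone is held as its difluoroboron chelate until the aqueous hydrolysis releases it.

Step 3
Reactants: 6 1-(2-hydroxy-3,4,5,6-tetramethoxyphenyl)ethan-1-one; 7 ethyl 2,2-diethoxyacetate
Product: 10 5,6,7,8-tetramethoxy-4-oxo-4H-chromene-2-carbaldehyde, via diketone acetal 8 (not isolated), via chromone acetal 9 (not isolated)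
Conditions: NaH, THF, 0 → 65 °C; then 3 M aq. HCl, AcOH, 60 °C
Reagents that add atoms: water, SMILES O
Why: Crossed Claisen condensation of the phenoxide–enolate dianion of 6 with the practically non-enolisable, inductively activated ester gives the 1,3-diketone, and aqueous acid then drives cyclodehydration onto the phenol (a standard chromone ring closure) and hydrolysis of the diethyl acetal, so that the C2 substituent arrives at the aldehyde oxidation level without redox steps.

Step 4
Reactants: 10 5,6,7,8-tetramethoxy-4-oxo-4H-chromene-2-carbaldehyde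
Product: 12 2-ethynyl-5,6,7,8-tetramethoxy-4H-chromen-4-one, via diazoalkene 11 (not isolated)
Conditions: dimethyl (1-diazo-2-oxopropyl)phosphonate, K2CO3, MeOH, 0 °C → rt
Reagents that add atoms: dimethyl (1-diazo-2-oxopropyl)phosphonate, SMILES COP(=O)(OC)C(=[N+]=[N-])C(C)=O
Why: Seyferth–Gilbert homologation in its Ohira–Bestmann form: methanolysis of the reagent frees the diazomethylphosphonate anion, whose Horner–Wadsworth–Emmons-type reaction with the aldehyde gives diazoalkene 11, and loss of N2 followed by 1,2-hydrogen shift gives the terminal alkyne under carbonate conditions mild enough for the pyranone ring.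

Step 5
Reactants: 12 2-ethynyl-5,6,7,8-tetramethoxy-4H-chromen-4-one; 13 (E)-1-methoxy-3-(trimethylsilyloxy)buta-1,3-diene
Product: 16 2-(4-hydroxyphenyl)-5,6,7,8-tetramethoxy-4H-chromen-4-one, via cycloadduct 14 (not isolated), via aryl silyl ether 15 (not isolated)
Conditions: 13 (3 equiv), toluene, 110 °C, sealed tube; then 1 M aq. HCl, THF, rt
Reagents that add atoms: none
Why: Proposed new method: in 12 the C4 carbonyl withdraws electron density from the ethynyl group by way of the C2=C3 bond, so the LUMO is lowered and its largest alkyne coefficient lies on the terminal carbon; the electron-rich diene should therefore add in a normal-demand, asynchronous [4+2] cycloaddition in which its CH2 terminus (C4) bonds first to the alkyne CH (forming C2'–C3') and its methoxy-bearing C1 then closes onto the internal alkyne carbon (forming C1'–C6'). The closest known reaction type is the Diels–Alder reaction of 1-alkoxy-3-silyloxybutadienes with acetylenic ketones and esters, which gives para-acyl phenols after elimination, whereas a 2-alkynyl-4-pyranone activated only vinylogously has not been used as the dienophile. Ring B is closed by this intermolecular [4+2] cycloaddition, each new bond joining one diene terminus to one alkyne carbon, and the cyclohexa-1,4-diene 14 aromatises by loss of methanol to 15, whose silyl ether is cleaved in the acid work-up. No stereocentre survives: the CH(OMe) carbon of 14 is formed as a racemate and becomes an ortho C–H of ring B. The step needs regioselectivity (oxygen para to C1') and chemoselectivity for the alkyne over C2=C3 and the C4 carbonyl; the first should follow from pairing the diene CH2 terminus, its most nucleophilic carbon, with the electron-poor alkyne CH, the second from the terminal alkyne being unhindered while C2 is fully substituted and C3 carries no acceptor, and from the absence of a Lewis acid that would invite hetero-Diels–Alder or Mukaiyama-type addition at C4 or C2.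

Step 6
Reactants: 16 2-(4-hydroxyphenyl)-5,6,7,8-tetramethoxy-4H-chromen-4-one
Product: 17 5,6,7,8-tetramethoxy-2-(4-methoxyphenyl)-4H-chromen-4-one
Conditions: MeI, K2CO3, acetone, 56 °C
Reagents that add atoms: iodomethane, SMILES CI
Why: Williamson ether synthesis: K2CO3 deprotonates the 4'-phenol, the only acidic group in 16, and the phenoxide is methylated by SN2 attack on iodomethane.

Step 7
Reactants: 17 5,6,7,8-tetramethoxy-2-(4-methoxyphenyl)-4H-chromen-4-one
Product: 19 3-hydroxy-5,6,7,8-tetramethoxy-2-(4-methoxyphenyl)-4H-chromen-4-one, via epoxide 18 (not isolated)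
Conditions: DMDO (acetone solution), CH2Cl2, 0 °C → rt; evaporate; then p-TsOH·H2O (cat.), CH2Cl2, rt
Reagents that add atoms: dimethyldioxirane, SMILES CC1(C)OO1
Why: Dimethyldioxirane epoxidises the C2=C3 bond of flavones under neutral conditions, and acid then opens the oxirane at C2 (cation stabilised by O1 and the 4-methoxyphenyl ring) with loss of H3 to give the enol, that is the 3-hydroxychromone, a known flavone-to-flavonol sequence that leaves no stereocentre; ring A has no C–H for competing arene oxidation.

Compound list
1 | 1,2,3,4-tetramethoxybenzene | COc1ccc(OC)c(OC)c1OC | starting material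
2 | (2,3,4,5-tetramethoxyphenyl)lithium | [Li]c1cc(OC)c(OC)c(OC)c1OC | intermediate (not isolated)
3 | dimethyl (2,3,4,5-tetramethoxyphenyl)boronate | COB(OC)c1cc(OC)c(OC)c(OC)c1OC | intermediate (not isolated)
4 | 2,3,4,5-tetramethoxyphenol | COc1cc(O)c(OC)c(OC)c1OC | intermediate
5 | difluoroboron chelate of ketone 6 (phenolate O–BF2 with the acetyl oxygen coordinated to boron, six-membered chelate ring) | CC1=[O+][B-](F)(F)Oc2c(OC)c(OC)c(OC)c(OC)c12 | intermediate (not isolated)
6 | 1-(2-hydroxy-3,4,5,6-tetramethoxyphenyl)ethan-1-one | CC(=O)c1c(O)c(OC)c(OC)c(OC)c1OC | intermediate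
7 | ethyl 2,2-diethoxyacetate | CCOC(=O)C(OCC)OCC | starting material
8 | 4,4-diethoxy-1-(2-hydroxy-3,4,5,6-tetramethoxyphenyl)butane-1,3-dione | CCOC(OCC)C(=O)CC(=O)c1c(O)c(OC)c(OC)c(OC)c1OC | intermediate (not isolated)
9 | 2-(diethoxymethyl)-5,6,7,8-tetramethoxy-4H-chromen-4-one | CCOC(OCC)c1cc(=O)c2c(OC)c(OC)c(OC)c(OC)c2o1 | intermediate (not isolated)
10 | 5,6,7,8-tetramethoxy-4-oxo-4H-chromene-2-carbaldehyde | O=Cc1cc(=O)c2c(OC)c(OC)c(OC)c(OC)c2o1 | intermediate
11 | 2-(2-diazoethenyl)-5,6,7,8-tetramethoxy-4H-chromen-4-one | [N-]=[N+]=C=Cc1cc(=O)c2c(OC)c(OC)c(OC)c(OC)c2o1 | intermediate (not isolated)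
12 | 2-ethynyl-5,6,7,8-tetramethoxy-4H-chromen-4-one | C#Cc1cc(=O)c2c(OC)c(OC)c(OC)c(OC)c2o1 | intermediate
13 | (E)-1-methoxy-3-(trimethylsilyloxy)buta-1,3-diene | CO/C=C/C(=C)O[Si](C)(C)C | starting material
14 | 2-[6-methoxy-4-(trimethylsilyloxy)cyclohexa-1,4-dien-1-yl]-5,6,7,8-tetramethoxy-4H-chromen-4-one (racemic at the CH–OMe carbon) | COC1C=C(O[Si](C)(C)C)CC=C1c1cc(=O)c2c(OC)c(OC)c(OC)c(OC)c2o1 | intermediate (not isolated)
15 | 5,6,7,8-tetramethoxy-2-[4-(trimethylsilyloxy)phenyl]-4H-chromen-4-one | C[Si](C)(C)Oc1ccc(-c2cc(=O)c3c(OC)c(OC)c(OC)c(OC)c3o2)cc1 | intermediate (not isolated)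
16 | 2-(4-hydroxyphenyl)-5,6,7,8-tetramethoxy-4H-chromen-4-one | Oc1ccc(-c2cc(=O)c3c(OC)c(OC)c(OC)c(OC)c3o2)cc1 | intermediate
17 | 5,6,7,8-tetramethoxy-2-(4-methoxyphenyl)-4H-chromen-4-one | COc1ccc(-c2cc(=O)c3c(OC)c(OC)c(OC)c(OC)c3o2)cc1 | intermediate
18 | 2,3-epoxy-5,6,7,8-tetramethoxy-2-(4-methoxyphenyl)-2,3-dihydro-4H-chromen-4-one (2,3-oxide of 17; racemic, oxirane necessarily cis-fused to ring C) | COc1ccc(C23OC2C(=O)c2c(OC)c(OC)c(OC)c(OC)c2O3)cc1 | intermediate (not isolated)
19 | 3-hydroxy-5,6,7,8-tetramethoxy-2-(4-methoxyphenyl)-4H-chromen-4-one | COc1ccc(-c2oc3c(OC)c(OC)c(OC)c(OC)c3c(=O)c2O)cc1 | target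

Total step count: 7. Longest linear sequence: 7 steps (1 → 19).

Steps most likely to fail

1. Step 5 (Proposed new method). The diene may be consumed by polymerisation or adventitious hydrolysis before it adds to an alkyne that is activated only vinylogously. It may also add across C2=C3, or the first C–C bond may form without ring closure. The fallback uses known chemistry and brings ring B in preformed. It sets out from 6: Claisen–Schmidt condensation with 4-methoxybenzaldehyde (KOH, EtOH, rt) should give the chalcone (E)-1-(2-hydroxy-3,4,5,6-tetramethoxyphenyl)-3-(4-methoxyphenyl)prop-2-en-1-one F1. Oxidative cyclisation with catalytic iodine in DMSO at 130 °C (oxa-Michael closure, α-iodination, loss of HI) should then give flavone 17, where the route is rejoined; steps 3 to 6 are then not needed.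

2. Step 4. Methoxide or the diazophosphonate anion may add to C2 of ring C or to the alkyne of the product, which would open the pyranone or lead to methanol adducts and pyrazoles. The fallback avoids methanol and carbonate and sets out from 10. Stork–Zhao olefination with the ylide from (iodomethyl)triphenylphosphonium iodide and NaN(SiMe3)2 (THF, −78 °C) should give (Z)-2-(2-iodoethenyl)-5,6,7,8-tetramethoxy-4H-chromen-4-one F2. Anti-elimination of HI with Bu4NF in THF at rt, helped by the acidity of the vinylic hydrogen next to ring C, should give 12, where the route is rejoined.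

3. Step 7. Epoxidation of the electron-poor C2=C3 bond may be slow, so that oxidative degradation of the electron-rich rings or over-oxidation of the flavonol by remaining oxidant competes. The oxirane may also open along other paths than the one to the enol. The fallback replaces electrophilic oxidation by a C3 carbanion and sets out from 17. Deprotonation at C3 with LiN(iPr)2 (THF, −78 °C) should give [5,6,7,8-tetramethoxy-2-(4-methoxyphenyl)-4-oxo-4H-chromen-3-yl]lithium F3. Trapping with B(OMe)3 should give dimethyl [5,6,7,8-tetramethoxy-2-(4-methoxyphenyl)-4-oxo-4H-chromen-3-yl]boronate F4, and oxidation with H2O2/AcOH should give 19 directly.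

Further compounds
F1 | step 5 | (E)-1-(2-hydroxy-3,4,5,6-tetramethoxyphenyl)-3-(4-methoxyphenyl)prop-2-en-1-one | COc1ccc(/C=C/C(=O)c2c(O)c(OC)c(OC)c(OC)c2OC)cc1
F2 | step 4 | (Z)-2-(2-iodoethenyl)-5,6,7,8-tetramethoxy-4H-chromen-4-one | I/C=C\c1cc(=O)c2c(OC)c(OC)c(OC)c(OC)c2o1
F3 | step 7 | [5,6,7,8-tetramethoxy-2-(4-methoxyphenyl)-4-oxo-4H-chromen-3-yl]lithium | [Li]c1c(-c2ccc(OC)cc2)oc2c(OC)c(OC)c(OC)c(OC)c2c1=O
F4 | step 7 | dimethyl [5,6,7,8-tetramethoxy-2-(4-methoxyphenyl)-4-oxo-4H-chromen-3-yl]boronate | COB(OC)c1c(-c2ccc(OC)cc2)oc2c(OC)c(OC)c(OC)c(OC)c2c1=O
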